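Its constants stand for no real mixture; the flask was simulated.

In this closed, stirred vessel the solid feeds the solution from below, the held gas phase feeds it from above, and the target forms where the two meet.

    solid substrate ⇌ starting material, rate k1*(cs1 - [starting material]) while solid is left; crystals form when [starting material] > cs1 (cs1 = 35 mM, k1 = 0.0080 s⁻¹)
    gas phase ⇌ dissolved gas, rate k2*(csat - [dissolved gas]) (k2 = 0.029 s⁻¹, csat = 5.4 mM)
    starting material + dissolved gas → target (k3 = 1.2 L mol⁻¹ s⁻¹)

solid substrate 0.050 M; gas phase 5.4 mM (held); time 15 min

- solid substrate is a solid; its amount is given per volume of the solution
- at the start none of the gas is dissolved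
- at the start none of the solid substrate is in solution
- run time (flask): 15 min

- larch: doubling the solubility in step 1, all else as stated
- birch: doubling the dissolution coefficient of step 1, all else as stated
- alder: doubling the transfer coefficient of step 2, all else as stated
- maple: doubling the saturation concentration of gas phase, all else as stated

* amount of target at 15 min, in percent of the solid substrate charged
* the change that raises the amount of target at 15 min, in percent of the solid substrate charged most ("none" if none brings more than 2 percentage points) (larch / birch / alder / maple / none)
* amount of target at 15 min, in percent of the solid substrate charged, after alder

Into an empty solution, step 1 delivers at most 0.280 mM s⁻¹ and step 2 at most 0.157 mM s⁻¹. The gas is thus the slower feed, and I charge it 5.32 min to bring one equivalent for the solid substrate.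

I freeze what is nearly constant. Once c(starting material) lies well below k2/k3, 24.2 mM, c(dissolved gas) stays near csat, and step 3 becomes pseudo-first-order with constant 0.389 min⁻¹. Paying for the gas first and decaying afterwards leaves exp(−kt·(t − 5.32 min)) of the charge.

But this puts the solid in solution at time zero, whereas the solution fills with time constant 2.08 min, which is not small against the 9.68 min remaining. So I add it. The debt time, the gas payment plus the filling lag, is 7.40 min, and the fraction converted is 1 − exp(−kt·(t − debt)).

Might crystals upset this? At c(starting material) = cs1, dissolution stops while step 3 still consumes about 0.0926 mM s⁻¹, so I expect none. The gas's own lag, 0.575 min, is shorter than the filling lag, and I drop it.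

| flask | debt time | reckoned target |
|---|---|---|
| flask | 7.40 min | 94.8% |
| alder | 4.74 min | 98.1% |
| birch | 6.36 min | 96.5% |
| maple | 4.74 min | >99.9% |

Larch touches no term of the debt, so I credit it generously with the whole lag struck out, which gives 97.7%. My choice is maple.

The forecast gives 95.1% (range 93.5% to 96.5%), 97.9% after alder, and maple as the best change, on the ground of a “doubled gas drive”.

The simulation gives 95.2%, 98.0% after alder, and maple as the best change, with a gain of 4.8 percentage points.

The flask is not at rest at the asked time: 4.79% of the charge still stands as starting material. Ten times the time brings target to 100%, a further 4.8 points. With the debt paid, the reckoning leaves 0.0153% of the charge unconverted at 30.0 min, where the simulated target is >99.9%. The answer is still time-sensitive: a reading at 12.8 min, or a charge of 0.0640 M, moves it by 5 points.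

A neighbour flask holds 0.013 M of solid substrate, all else as in the flask, so its debt time is 3.47 min and the reckoning gives 98.9%. The simulation gives 99.3% for that neighbour flask.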